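**Strategy.** The ten-membered ring is opened at C8–C9, the bond between the two adjacent ester-bearing carbinols, of which C9 also carries C10 of the C1–C10 epoxide (a former alkene). In the forward sense an enal bis(4-methoxybenzyl) acetal is turned into a γ-alkoxyallylchromium that adds through C9 to the C8 aldehyde. One operation closes the carbocycle, forms C8–C9, sets C8 and C9 anti with only C9 protected, and places the Z alkene at C10=C1. The precursor is an acyclic C8 aldehyde (C7 R, isopropenyl) carrying the Z C4=C5 alkene, the silylated 3S carbinol and the E C1=C10 enal acetal.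

Key step: step 16

Remark: ring numbering C1–C10 (C7 isopropenyl with C11, methyls on C4 and C10) is used for all intermediates; in it the target is 1R,3S,4S,5S,7R,8S,9S,10R, the C9 oxygen is cis to the C1–C10 epoxide oxygen on the ring and the C3 oxygen is trans to the C4–C5 epoxide oxygen, so the two hydroxyl-directed epoxidations use different oxidants.

Step 1
Reactants: 1 3-methylbut-2-enoic acid; 2 (R)-4-benzyloxazolidin-2-one
Product: 4 (R)-4-benzyl-3-(3-methylbut-2-enoyl)oxazolidin-2-one, via mixed pivalic anhydride 3 (not isolated)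
Conditions: t-BuCOCl, Et3N, THF, −20 °C; then LiCl, 2, −20 °C to rt
Reagents that add atoms: none
Why: N-acylation of the oxazolidinone through the mixed pivalic anhydride under LiCl/Et3N activation is a standard route to Evans imides from enoic acids and creates no stereocentre.

Step 2
Reactants: 5 but-2-yn-1-ol
Product: 7 (Z)-3-iodobut-2-en-1-ol, via cyclic alkenylalanate 6 (not isolated)
Conditions: NaAlH2(OCH2CH2OMe)2, THF, 0 °C to rt; then I2, −78 to 0 °C
Reagents that add atoms: iodine, II
Why: hydroxyl-directed trans-hydroalumination of the propargylic alcohol places aluminium on C3 inside a five-membered alkoxyaluminate, and iodinolysis with retention fixes iodine cis to the CH2OH group, which is the Z geometry needed for the future C4=C5 alkene.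

Step 3
Reactants: 7 (Z)-3-iodobut-2-en-1-ol
Product: 8 (Z)-1-bromo-3-iodobut-2-ene
Conditions: PBr3, Et2O, 0 °C
Reagents that add atoms: phosphorus tribromide, BrP(Br)Br
Why: PBr3 converts the primary allylic alcohol into the bromide at 0 °C without touching the alkenyl iodide or its geometry.

Step 4
Reactants: 4 (R)-4-benzyl-3-(3-methylbut-2-enoyl)oxazolidin-2-one; 8 (Z)-1-bromo-3-iodobut-2-ene
Product: 10 (R)-4-benzyl-3-[(2R,4Z)-5-iodo-2-(prop-1-en-2-yl)hex-4-enoyl]oxazolidin-2-one, via sodium dienolate 9 (not isolated)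
Conditions: NaN(SiMe3)2, THF, −78 °C; then 8, −78 to −40 °C
Reagents that add atoms: none
Why: γ-deprotonation gives the chelated Z(O) dienolate, which undergoes deconjugative Evans alkylation at the α-carbon on the face opposite the benzyl group, so that C7 is formed R and the isopropenyl group appears.

Step 5
Reactants: 10 (R)-4-benzyl-3-[(2R,4Z)-5-iodo-2-(prop-1-en-2-yl)hex-4-enoyl]oxazolidin-2-one
Product: 11 (2R,4Z)-5-iodo-2-(prop-1-en-2-yl)hex-4-en-1-ol
Conditions: LiBH4, MeOH (1 equiv), Et2O, 0 °C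
Reagents that add atoms: none
Why: reductive removal of the oxazolidinone with LiBH4 gives the primary C8 alcohol without epimerising C7, leaves the alkenyl iodide intact and returns the auxiliary.

Step 6
Reactants: 11 (2R,4Z)-5-iodo-2-(prop-1-en-2-yl)hex-4-en-1-ol
Product: 12 tert-butyl{[(2R,4Z)-5-iodo-2-(prop-1-en-2-yl)hex-4-en-1-yl]oxy}dimethylsilane
Conditions: t-BuMe2SiCl, imidazole, DMF, 0 °C to rt
Reagents that add atoms: tert-butyldimethylsilyl chloride, CC(C)(C)[Si](C)(C)Cl
Why: silylation masks the only acidic proton before the halogen–lithium exchange (a free C8 hydroxyl would later add to the enone in a conjugate sense) and gives a group that fluoride removes in the presence of a hindered secondary silyl ether.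

Step 7
Reactants: 13 methyl 3,3-dimethoxypropanoate
Product: 14 N,3,3-trimethoxy-N-methylpropanamide
Conditions: MeNH(OMe)·HCl, i-PrMgCl, THF, −20 °C
Reagents that add atoms: N,O-dimethylhydroxylamine hydrochloride, CNOC.Cl
Why: aminolysis of the methyl ester by the magnesium amide of N,O-dimethylhydroxylamine is the standard one-step preparation of a Weinreb amide and tolerates the acetal.

Step 8
Reactants: 12 tert-butyl{[(2R,4Z)-5-iodo-2-(prop-1-en-2-yl)hex-4-en-1-yl]oxy}dimethylsilane; 14 N,3,3-trimethoxy-N-methylpropanamide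
Product: 16 (4Z,7R)-8-(tert-butyldimethylsilyloxy)-1,1-dimethoxy-4-methyl-7-(prop-1-en-2-yl)oct-4-en-3-one, via alkenyllithium 15 (not isolated)
Conditions: t-BuLi (2.1 equiv), Et2O, −78 °C; then 14, −78 to −40 °C; aq NH4Cl
Reagents that add atoms: none
Why: iodine–lithium exchange proceeds with retention of the alkene geometry and the alkenyllithium adds once to the Weinreb amide, whose chelated tetrahedral adduct releases the Z enone only on work-up, which forms the C3–C4 bond.

Step 9
Reactants: 16 (4Z,7R)-8-(tert-butyldimethylsilyloxy)-1,1-dimethoxy-4-methyl-7-(prop-1-en-2-yl)oct-4-en-3-one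
Product: 17 (3S,4Z,7R)-8-(tert-butyldimethylsilyloxy)-1,1-dimethoxy-4-methyl-7-(prop-1-en-2-yl)oct-4-en-3-ol
Conditions: (R)-2-methyl-CBS-oxazaborolidine (0.2 equiv), catecholborane, toluene, −78 °C
Reagents that add atoms: none
Why: in the Corey–Bakshi–Shibata reduction the α-methylalkenyl group acts as the large and the CH2 side as the small substituent, so the (R)-catalyst should deliver hydride to give the 3S allylic alcohol, and catecholborane at −78 °C does not hydroborate the alkenes.

Step 10
Reactants: 17 (3S,4Z,7R)-8-(tert-butyldimethylsilyloxy)-1,1-dimethoxy-4-methyl-7-(prop-1-en-2-yl)oct-4-en-3-ol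
Product: 18 C3 tert-butyldiphenylsilyl ether of 17 (3S,4Z,7R)
Conditions: t-BuPh2SiCl, imidazole, DMAP (cat.), DMF, rt to 40 °C
Reagents that add atoms: tert-butyldiphenylsilyl chloride, CC(C)(C)[Si](Cl)(c1ccccc1)c1ccccc1
Why: silylation of the secondary allylic alcohol leaves C3 unchanged and gives an ether that withstands fluoride at 0 °C, Me3SiI/CrCl2 and DDQ.

Step 11
Reactants: 18 C3 tert-butyldiphenylsilyl ether of 17
Product: 20 (3S,4Z,7R)-8-(tert-butyldimethylsilyloxy)-3-(tert-butyldiphenylsilyloxy)-4-methyl-7-(prop-1-en-2-yl)oct-4-enal, via collidinium salt 19 (not isolated)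
Conditions: Et3SiOTf, 2,4,6-collidine, CH2Cl2, 0 °C; then H2O
Reagents that add atoms: water, O
Why: silyl triflate and collidine convert the dimethyl acetal into a pyridinium-type salt that water hydrolyses to the C1 aldehyde under nearly neutral conditions, which spares both silyl ethers and avoids β-elimination of the C3 silyloxy group.

Step 12
Reactants: 20 (3S,4Z,7R)-8-(tert-butyldimethylsilyloxy)-3-(tert-butyldiphenylsilyloxy)-4-methyl-7-(prop-1-en-2-yl)oct-4-enal; 21 2-(triphenylphosphoranylidene)propanal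
Product: 22 (2E,5S,6Z,9R)-10-(tert-butyldimethylsilyloxy)-5-(tert-butyldiphenylsilyloxy)-2,6-dimethyl-9-(prop-1-en-2-yl)deca-2,6-dienal
Conditions: toluene, 80 °C
Reagents that add atoms: none
Why: Wittig olefination with the stabilised formyl ylide gives the 2-methyl-2-enal with E geometry (C9 trans to C2) and is mild enough for the β-silyloxy aldehyde.

Step 13
Reactants: 22 (2E,5S,6Z,9R)-10-(tert-butyldimethylsilyloxy)-5-(tert-butyldiphenylsilyloxy)-2,6-dimethyl-9-(prop-1-en-2-yl)deca-2,6-dienal
Product: 23 bis(4-methoxybenzyl) acetal of 22 at C9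
Conditions: 4-MeOC6H4CH2OSiMe3 (2.5 equiv; from the alcohol and Me3SiCl/Et3N), Me3SiOTf (5 mol %), CH2Cl2, −78 °C; pyridine quench
Reagents that add atoms: (4-methoxybenzyloxy)trimethylsilane, COc1ccc(CO[Si](C)(C)C)cc1
Why: silyl-triflate-catalysed acetalisation with an alkoxysilane forms the dibenzylic acetal at −78 °C without free protic acid or water, so the acid-sensitive 4-methoxybenzyl alcohol is never exposed, the alkene stays in place and the silyl ethers survive.

Step 14
Reactants: 23 bis(4-methoxybenzyl) acetal of 22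
Product: 24 (2R,4Z,6S,8E)-10,10-bis(4-methoxybenzyloxy)-6-(tert-butyldiphenylsilyloxy)-5,9-dimethyl-2-(prop-1-en-2-yl)deca-4,8-dien-1-ol
Conditions: Bu4NF (1.1 equiv), THF, 0 °C
Reagents that add atoms: none
Why: fluoride removes the unhindered primary tert-butyldimethylsilyl ether much faster than the hindered secondary tert-butyldiphenylsilyl ether and does not affect the acetal.

Step 15
Reactants: 24 (2R,4Z,6S,8E)-10,10-bis(4-methoxybenzyloxy)-6-(tert-butyldiphenylsilyloxy)-5,9-dimethyl-2-(prop-1-en-2-yl)deca-4,8-dien-1-ol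
Product: 25 (2R,4Z,6S,8E)-10,10-bis(4-methoxybenzyloxy)-6-(tert-butyldiphenylsilyloxy)-5,9-dimethyl-2-(prop-1-en-2-yl)deca-4,8-dienal
Conditions: Dess–Martin periodinane, NaHCO3, CH2Cl2, 0 °C; used at once
Reagents that add atoms: none
Why: buffered Dess–Martin oxidation gives the α-branched β,γ-unsaturated C8 aldehyde without epimerising C7, moving the isopropenyl alkene into conjugation or hydrolysing the acetal.

Step 16
Reactants: 25 (2R,4Z,6S,8E)-10,10-bis(4-methoxybenzyloxy)-6-(tert-butyldiphenylsilyloxy)-5,9-dimethyl-2-(prop-1-en-2-yl)deca-4,8-dienal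
Product: 28 (1S,2R,3Z,6S,7Z,10R)-6-(tert-butyldiphenylsilyloxy)-2-(4-methoxybenzyloxy)-3,7-dimethyl-10-(prop-1-en-2-yl)cyclodeca-3,7-dien-1-ol, via alkoxyallyl iodide 26 (not isolated), via allylchromium 27 (not isolated)
Conditions: CrCl2 (8 equiv), THF, −30 °C; 25 and Me3SiI (1.2 equiv, in CH2Cl2) added together by syringe pump to 3 mM; −30 to 0 °C; aq NaHCO3
Reagents that add atoms: none
Why: Proposed new method: Me3SiI ionises the allylic acetal and iodide returns to give the alkoxyallyl iodide 26, which two equivalents of divalent chromium reduce to the trivalent allylchromium 27 with the metal on C1 and a conjugated E enol ether at C9=C10; 27 then adds to the aldehyde through its oxygen-bearing terminus C9 in a six-membered Zimmerman–Traxler chair (SE2′), which forms C8–C9 and returns the alkene to C10=C1. The closest known reactions are the intermolecular addition of γ-alkoxyallylchromium reagents generated from enal acetals with Me3SiI/CrCl2 and the intramolecular Nozaki–Hiyama allylation used to close medium rings, but the two have not been combined. The ten-membered carbocycle closes by 10-exo-trig attack on the aldehyde carbonyl with C9, C10 and C1 of the allyl unit all ending in the ring. C8 and C9 are set together by the chair, in which the C7 substituent of the aldehyde and the C9 alkoxy group are both equatorial and therefore end anti, while their sense relative to C7 should follow Felkin–Anh addition with the isopropenyl group anti to the incoming carbon and the ring chain at C6 gauche, as ring closure favours. The step needs attack through C9 and not C1 (enol-ether conjugation keeps chromium on C1; attack through C1 would give an eight-membered ring), the Z C10=C1 alkene (the C2 chain should take the axial site on C1, away from the C10 methyl and as the six-atom tether to C8 demands) and ring closure over oligomerisation (slow addition at high dilution). The E geometry of the enal does not matter because it is lost at the allylmetal stage.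

Step 17
Reactants: 28 (1S,2R,3Z,6S,7Z,10R)-6-(tert-butyldiphenylsilyloxy)-2-(4-methoxybenzyloxy)-3,7-dimethyl-10-(prop-1-en-2-yl)cyclodeca-3,7-dien-1-ol
Product: 29 C8 angelate of 28
Conditions: angelic acid, 2,4,6-Cl3C6H2COCl, Et3N, toluene, rt; then 28, 80 °C
Reagents that add atoms: angelic acid [(Z)-2-methylbut-2-enoic acid], C/C=C(C)\C(=O)O
Why: Yamaguchi-type mixed-anhydride esterification run without DMAP acylates the hindered C8 alcohol with retention and avoids the nucleophile-induced isomerisation of the angelate to the tiglate.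

Step 18
Reactants: 29 C8 angelate of 28
Product: 30 C9 allylic alcohol (C8 angelate; C3 silyl ether; Z,Z-diene)
Conditions: DDQ, CH2Cl2/pH 7 buffer, 0 °C
Reagents that add atoms: none
Why: oxidative cleavage of the 4-methoxybenzyl ether by DDQ in buffered wet CH2Cl2 frees the C9 hydroxyl without affecting the angelate, the silyl ether or the alkenes.

Step 19
Reactants: 30 C9 allylic alcohol
Product: 31 C1–C10 epoxide of 30 with the epoxide oxygen cis to the C9 hydroxyl (1R,10S)
Conditions: VO(acac)2 (5 mol %), t-BuOOH, CH2Cl2, 0 °C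
Reagents that add atoms: tert-butyl hydroperoxide, CC(C)(C)OO
Why: the vanadium alkoxide of the C9 allylic alcohol delivers oxygen only to C10=C1, and because this catalyst reacts through the conformer with a small O–C9–C10=C1 dihedral angle (also favoured by the geminal C10 methyl), Z-allylic alcohols in medium rings are expected to give the cis (erythro) epoxy alcohol, which sets C1 and C10, while the silyl-protected C4=C5 alkene, the isopropenyl group and the angelate carry no binding hydroxyl and stay untouched.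

Step 20
Reactants: 31 C1–C10 epoxy alcohol
Product: 32 C9 acetate of 31
Conditions: Ac2O, pyridine, DMAP (cat.), CH2Cl2, 0 °C to rt
Reagents that add atoms: acetic anhydride, CC(=O)OC(C)=O
Why: standard acetylation of the secondary C9 alcohol proceeds with retention, and the epoxide and the angelate tolerate the mild base.

Step 21
Reactants: 32 C9 acetate
Product: 33 C3 allylic alcohol (C8 angelate; C9 acetate; C1–C10 epoxide)
Conditions: Bu4NF, AcOH (1:1), THF, rt
Reagents that add atoms: none
Why: acetic-acid-buffered fluoride cleaves the tert-butyldiphenylsilyl ether while the buffer keeps the two esters from migrating or hydrolysing and the epoxide from opening.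

Step 22
Reactants: 33 C3 allylic alcohol
Product: 34 C4–C5 epoxide of 33 with the epoxide oxygen trans to the C3 hydroxyl (4R,5S)
Conditions: m-CPBA (1.1 equiv), NaHCO3, CH2Cl2, 0 °C
Reagents that add atoms: 3-chloroperbenzoic acid, O=C(OO)c1cccc(Cl)c1
Why: hydrogen-bond-directed Prilezhaev epoxidation of the Z-allylic alcohol should proceed through the allylic-strain-minimised conformer (C3–H eclipsing the alkene, hydroxyl outside) from the peripheral face, which gives the threo (trans) epoxy alcohol and so sets C4 and C5, and the trisubstituted hydroxyl-assisted C4=C5 alkene should react faster than the isopropenyl group and the electron-poor angelate.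

Step 23
Reactants: 34 C4–C5 epoxy alcohol
Product: 35 CNP0220329.1
Conditions: angelic acid, 2,4,6-Cl3C6H2COCl, Et3N, toluene, rt; then 34, 60–80 °C
Reagents that add atoms: angelic acid [(Z)-2-methylbut-2-enoic acid], C/C=C(C)\C(=O)O
Why: the same DMAP-free mixed-anhydride esterification acylates the C3 epoxy alcohol with retention under weakly basic, non-nucleophilic conditions that neither open the epoxides nor trigger Payne rearrangement, which completes the target.

**Compound list**

1 | 3-methylbut-2-enoic acid | CC(C)=CC(=O)O | starting material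
2 | (R)-4-benzyloxazolidin-2-one | O=C1N[C@H](Cc2ccccc2)CO1 | starting material
3 | 3-methylbut-2-enoic pivalic anhydride | CC(C)=CC(=O)OC(=O)C(C)(C)C | intermediate
4 | (R)-4-benzyl-3-(3-methylbut-2-enoyl)oxazolidin-2-one | CC(C)=CC(=O)N1[C@H](Cc2ccccc2)COC1=O | intermediate
5 | but-2-yn-1-ol | CC#CCO | starting material
6 | sodium cyclic alkenylalanate (five-membered O–Al–C3=C2–C1 ring, two 2-methoxyethoxy groups on Al) | CC1=CCO[Al-]1(OCCOC)OCCOC.[Na+] | intermediate
7 | (Z)-3-iodobut-2-en-1-ol | OC/C=C(C)\I | intermediate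
8 | (Z)-1-bromo-3-iodobut-2-ene | BrC/C=C(C)\I | intermediate
9 | sodium Z(O)-dienolate of 4 | C=C(C)/C=C(\[O-])N1[C@H](Cc2ccccc2)COC1=O.[Na+] | intermediate
10 | (R)-4-benzyl-3-[(2R,4Z)-5-iodo-2-(prop-1-en-2-yl)hex-4-enoyl]oxazolidin-2-one | C=C(C)[C@@H](C/C=C(C)\I)C(=O)N1[C@H](Cc2ccccc2)COC1=O | intermediate
11 | (2R,4Z)-5-iodo-2-(prop-1-en-2-yl)hex-4-en-1-ol | C=C(C)[C@@H](C/C=C(C)\I)CO | intermediate
12 | tert-butyl{[(2R,4Z)-5-iodo-2-(prop-1-en-2-yl)hex-4-en-1-yl]oxy}dimethylsilane | C=C(C)[C@@H](C/C=C(C)\I)CO[Si](C)(C)C(C)(C)C | intermediate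
13 | methyl 3,3-dimethoxypropanoate | COC(=O)CC(OC)OC | starting material
14 | N,3,3-trimethoxy-N-methylpropanamide | CON(C)C(=O)CC(OC)OC | intermediate
15 | alkenyllithium from 12 (lithium on C4, Z) | C=C(C)[C@@H](C/C=C(C)\[Li])CO[Si](C)(C)C(C)(C)C | intermediate
16 | (4Z,7R)-8-(tert-butyldimethylsilyloxy)-1,1-dimethoxy-4-methyl-7-(prop-1-en-2-yl)oct-4-en-3-one | C=C(C)[C@@H](C/C=C(C)\C(=O)CC(OC)OC)CO[Si](C)(C)C(C)(C)C | intermediate
17 | (3S,4Z,7R)-8-(tert-butyldimethylsilyloxy)-1,1-dimethoxy-4-methyl-7-(prop-1-en-2-yl)oct-4-en-3-ol | C=C(C)[C@@H](C/C=C(C)\[C@@H](O)CC(OC)OC)CO[Si](C)(C)C(C)(C)C | intermediate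
18 | (3S,4Z,7R)-8-(tert-butyldimethylsilyloxy)-3-(tert-butyldiphenylsilyloxy)-1,1-dimethoxy-4-methyl-7-(prop-1-en-2-yl)oct-4-ene | C=C(C)[C@@H](C/C=C(C)\[C@@H](O[Si](c1ccccc1)(c1ccccc1)C(C)(C)C)CC(OC)OC)CO[Si](C)(C)C(C)(C)C | intermediate
19 | N-(1-methoxyalkyl)-2,4,6-trimethylpyridinium triflate from 18 (mixed N,O-acetal at C1) | C=C(C)[C@@H](C/C=C(C)\[C@@H](O[Si](c1ccccc1)(c1ccccc1)C(C)(C)C)CC(OC)[n+]1c(C)cc(C)cc1C)CO[Si](C)(C)C(C)(C)C.[O-]S(=O)(=O)C(F)(F)F | intermediate
20 | (3S,4Z,7R)-8-(tert-butyldimethylsilyloxy)-3-(tert-butyldiphenylsilyloxy)-4-methyl-7-(prop-1-en-2-yl)oct-4-enal | C=C(C)[C@@H](C/C=C(C)\[C@@H](O[Si](c1ccccc1)(c1ccccc1)C(C)(C)C)CC=O)CO[Si](C)(C)C(C)(C)C | intermediate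
21 | 2-(triphenylphosphoranylidene)propanal | CC(C=O)=P(c1ccccc1)(c1ccccc1)c1ccccc1 | starting material
22 | (2E,5S,6Z,9R)-10-(tert-butyldimethylsilyloxy)-5-(tert-butyldiphenylsilyloxy)-2,6-dimethyl-9-(prop-1-en-2-yl)deca-2,6-dienal | C=C(C)[C@@H](C/C=C(C)\[C@@H](O[Si](c1ccccc1)(c1ccccc1)C(C)(C)C)C/C=C(C)/C=O)CO[Si](C)(C)C(C)(C)C | intermediate
23 | bis(4-methoxybenzyl) acetal of 22 (acetal at ring C9; C8 silyl ether) | C=C(C)[C@@H](C/C=C(C)\[C@@H](O[Si](c1ccccc1)(c1ccccc1)C(C)(C)C)C/C=C(C)/C(OCc1ccc(OC)cc1)OCc1ccc(OC)cc1)CO[Si](C)(C)C(C)(C)C | intermediate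
24 | (2R,4Z,6S,8E)-10,10-bis(4-methoxybenzyloxy)-6-(tert-butyldiphenylsilyloxy)-5,9-dimethyl-2-(prop-1-en-2-yl)deca-4,8-dien-1-ol | C=C(C)[C@@H](C/C=C(C)\[C@@H](O[Si](c1ccccc1)(c1ccccc1)C(C)(C)C)C/C=C(C)/C(OCc1ccc(OC)cc1)OCc1ccc(OC)cc1)CO | intermediate
25 | (2R,4Z,6S,8E)-10,10-bis(4-methoxybenzyloxy)-6-(tert-butyldiphenylsilyloxy)-5,9-dimethyl-2-(prop-1-en-2-yl)deca-4,8-dienal (ring C8 aldehyde) | O=C[C@@H](C(C)=C)C/C=C(C)\[C@@H](O[Si](c1ccccc1)(c1ccccc1)C(C)(C)C)C/C=C(C)/C(OCc1ccc(OC)cc1)OCc1ccc(OC)cc1 | intermediate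
26 | alkoxyallyl iodide from 25 (C9 iodo 4-methoxybenzyl ether, in equilibrium with the C1 allylic iodide) | O=C[C@@H](C(C)=C)C/C=C(C)\[C@@H](O[Si](c1ccccc1)(c1ccccc1)C(C)(C)C)C/C=C(C)/C(I)OCc1ccc(OC)cc1 | intermediate
27 | allylchromium from 26 (CrCl2 unit of trivalent chromium on C1; E enol ether C9=C10) | O=C[C@@H](C(C)=C)C/C=C(C)\[C@@H](O[Si](c1ccccc1)(c1ccccc1)C(C)(C)C)CC([Cr](Cl)Cl)/C(C)=C/OCc1ccc(OC)cc1 | intermediate
28 | (1S,2R,3Z,6S,7Z,10R)-6-(tert-butyldiphenylsilyloxy)-2-(4-methoxybenzyloxy)-3,7-dimethyl-10-(prop-1-en-2-yl)cyclodeca-3,7-dien-1-ol (ring C8 OH, C9 OPMB, C3 OSi, C7 isopropenyl) | C=C(C)[C@H]1C/C=C(C)\[C@@H](O[Si](c2ccccc2)(c2ccccc2)C(C)(C)C)C/C=C(C)\[C@@H](OCc2ccc(OC)cc2)[C@H]1O | intermediate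
29 | C8 angelate of 28 | C=C(C)[C@H]1C/C=C(C)\[C@@H](O[Si](c2ccccc2)(c2ccccc2)C(C)(C)C)C/C=C(C)\[C@@H](OCc2ccc(OC)cc2)[C@H]1OC(=O)/C(C)=C\C | intermediate
30 | C9 alcohol: C8 angelate, C3 tert-butyldiphenylsilyl ether, Z,Z-diene | C=C(C)[C@H]1C/C=C(C)\[C@@H](O[Si](c2ccccc2)(c2ccccc2)C(C)(C)C)C/C=C(C)\[C@@H](O)[C@H]1OC(=O)/C(C)=C\C | intermediate
31 | C1–C10 epoxide of 30 (epoxide oxygen cis to C9 OH) | C=C(C)[C@H]1C/C=C(C)\[C@@H](O[Si](c2ccccc2)(c2ccccc2)C(C)(C)C)C[C@H]2O[C@@]2(C)[C@@H](O)[C@H]1OC(=O)/C(C)=C\C | intermediate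
32 | C9 acetate of 31 | C=C(C)[C@H]1C/C=C(C)\[C@@H](O[Si](c2ccccc2)(c2ccccc2)C(C)(C)C)C[C@H]2O[C@@]2(C)[C@@H](OC(C)=O)[C@H]1OC(=O)/C(C)=C\C | intermediate
33 | C3 alcohol: C8 angelate, C9 acetate, C1–C10 epoxide, Z C4=C5 alkene | C=C(C)[C@H]1C/C=C(C)\[C@@H](O)C[C@H]2O[C@@]2(C)[C@@H](OC(C)=O)[C@H]1OC(=O)/C(C)=C\C | intermediate
34 | C4–C5 epoxide of 33 (epoxide oxygen trans to C3 OH) | C=C(C)[C@H]1C[C@@H]2O[C@]2(C)[C@@H](O)C[C@H]2O[C@@]2(C)[C@@H](OC(C)=O)[C@H]1OC(=O)/C(C)=C\C | intermediate
35 | CNP0220329.1 (1R,3S,4S,5S,7R,8S,9S,10R; C3 and C8 angelates, C9 acetate, two epoxides) | C=C(C)[C@H]1C[C@@H]2O[C@]2(C)[C@@H](OC(=O)/C(C)=C\C)C[C@H]2O[C@@]2(C)[C@@H](OC(C)=O)[C@H]1OC(=O)/C(C)=C\C | target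

**Totals**

Total step count: 23.
Longest linear sequence: 21 steps (steps 2–6 and 8–23, from but-2-yn-1-ol); steps 1 and 7 are side branches.

**Steps most likely to fail**

1. Step 16 (Proposed new method). Several processes could defeat it:
- intermolecular addition (oligomerisation) may outrun ring closure;
- the allylmetal may add through C1 and close an eight-membered ring;
- leakage between chair arrangements may erode the anti and Z selectivities;
- the aldehyde may enolise and lose the C7 configuration before it is trapped;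
- Me3SiI may ionise a benzylic C–O bond instead of the acetal.

Fallback (known chemistry, sets out from 20 and returns at 30): the ring is closed at C9–C10 by an intramolecular Nozaki–Hiyama–Kishi coupling instead. Aldehyde 20 is converted by Stork–Zhao olefination, with the ylide from (1-iodoethyl)triphenylphosphonium iodide and NaN(SiMe3)2, into the Z alkenyl iodide F1. Bu4NF at 0 °C removes the primary silyl group to give the alcohol F2, and buffered Dess–Martin oxidation gives the C8 aldehyde F3. Corey–Seebach addition of 2-lithio-1,3-dithiane, expected to follow the Felkin–Anh mode with the isopropenyl group anti to the nucleophile, installs C9 and the C8 carbinol as the dithianyl carbinol F4. The DMAP-free mixed-anhydride angeloylation gives the angelate F5, and MeI/CaCO3 in aqueous MeCN unmasks the α-acyloxy aldehyde F6. CrCl2 with catalytic NiCl2 in DMSO/THF at high dilution then joins the C10 alkenyl iodide, with retention of its Z geometry, to the C9 aldehyde. Polar Felkin–Anh addition should place the new C9 hydroxyl anti to the C8 ester and give 30.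

2. Step 19. Oxygen may be delivered to the wrong alkene face if the ring holds the C9 hydroxyl in the outside position (allylic strain with C2), which would give the trans epoxy alcohol.

Fallback (sets out from 28 and returns at 31): the epoxidation is moved one stage earlier and steered by the other hydroxyl. In 28 the free homoallylic C8 hydroxyl lies on the same ring face as the C9 oxygen, so VO(acac)2/t-BuOOH bound at C8 should carry the oxidant to the required face of C10=C1 and give the epoxy alcohol F7. Mixed-anhydride angeloylation then gives the angelate F8, and DDQ removal of the 4-methoxybenzyl group returns 31.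

3. Step 22. The peracid may also epoxidise the isopropenyl group, or attack C4=C5 from the face that gives the cis epoxy alcohol.

Fallback (sets out from 33 and returns at 35): the C3 configuration is inverted so that a strictly hydroxyl-bound oxidant can be used. Dess–Martin oxidation of 33 gives the enone F9. Corey–Bakshi–Shibata reduction with (S)-2-methyl-CBS-oxazaborolidine and catecholborane gives the C3-epimeric allylic alcohol F10. VO(acac)2/t-BuOOH, which reacts only at the alkene next to the free hydroxyl and in the cis (erythro) mode of step 19, gives the epoxy alcohol F11. Mitsunobu esterification with angelic acid (PPh3, DIAD) then inverts C3 and gives 35 directly; isomerisation of the angelate to the tiglate would have to be checked.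

**Further compounds**

F1 | step 16 | Z alkenyl iodide from 20 (iodine on C10; C8 tert-butyldimethylsilyl ether; C3 tert-butyldiphenylsilyl ether) | C=C(C)[C@@H](C/C=C(C)\[C@@H](O[Si](c1ccccc1)(c1ccccc1)C(C)(C)C)C/C=C(C)\I)CO[Si](C)(C)C(C)(C)C
F2 | step 16 | primary C8 alcohol from F1 | C=C(C)[C@@H](C/C=C(C)\[C@@H](O[Si](c1ccccc1)(c1ccccc1)C(C)(C)C)C/C=C(C)\I)CO
F3 | step 16 | C8 aldehyde from F2 | O=C[C@@H](C(C)=C)C/C=C(C)\[C@@H](O[Si](c1ccccc1)(c1ccccc1)C(C)(C)C)C/C=C(C)\I
F4 | step 16 | (8S)-carbinol carrying a 1,3-dithian-2-yl group as C9 | C=C(C)[C@@H](C/C=C(C)\[C@@H](O[Si](c1ccccc1)(c1ccccc1)C(C)(C)C)C/C=C(C)\I)[C@H](O)C1SCCCS1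
F5 | step 16 | C8 angelate of F4 | C=C(C)[C@@H](C/C=C(C)\[C@@H](O[Si](c1ccccc1)(c1ccccc1)C(C)(C)C)C/C=C(C)\I)[C@H](OC(=O)/C(C)=C\C)C1SCCCS1
F6 | step 16 | C9 aldehyde with C8 angelate and C10 alkenyl iodide | C=C(C)[C@@H](C/C=C(C)\[C@@H](O[Si](c1ccccc1)(c1ccccc1)C(C)(C)C)C/C=C(C)\I)[C@H](OC(=O)/C(C)=C\C)C=O
F7 | step 19 | C1–C10 epoxide of 28 (C8 OH free, C9 4-methoxybenzyl ether) | C=C(C)[C@H]1C/C=C(C)\[C@@H](O[Si](c2ccccc2)(c2ccccc2)C(C)(C)C)C[C@H]2O[C@@]2(C)[C@@H](OCc2ccc(OC)cc2)[C@H]1O
F8 | step 19 | C8 angelate of F7 | C=C(C)[C@H]1C/C=C(C)\[C@@H](O[Si](c2ccccc2)(c2ccccc2)C(C)(C)C)C[C@H]2O[C@@]2(C)[C@@H](OCc2ccc(OC)cc2)[C@H]1OC(=O)/C(C)=C\C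
F9 | step 22 | C3 ketone (Z enone) from 33 | C=C(C)[C@H]1C/C=C(C)\C(=O)C[C@H]2O[C@@]2(C)[C@@H](OC(C)=O)[C@H]1OC(=O)/C(C)=C\C
F10 | step 22 | (3R)-allylic alcohol, C3 epimer of 33 | C=C(C)[C@H]1C/C=C(C)\[C@H](O)C[C@H]2O[C@@]2(C)[C@@H](OC(C)=O)[C@H]1OC(=O)/C(C)=C\C
F11 | step 22 | (3R)-4,5-epoxy alcohol, C3 epimer of 34 | C=C(C)[C@H]1C[C@@H]2O[C@]2(C)[C@H](O)C[C@H]2O[C@@]2(C)[C@@H](OC(C)=O)[C@H]1OC(=O)/C(C)=C\C
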